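## Retrosynthetic overview

1. The 7α-hydroperoxide with the C8=C9 alkene comes from a singlet-oxygen ene reaction on the C7=C8 alkene. The cinnamate comes from an acrylate and styrene by cross-metathesis, and the tertiary ester from methyllithium addition to a C4 ketone with in-situ acylation.
2. Ring B is closed second, by ring-closing metathesis of an allyl group on C10 and a 2-isopropylallyl group on C5. C1 is then reduced and C5 is protonated kinetically while C4 is still a silyl enol ether.
3. Key disconnection: the C9–C10 bond and the C10 quaternary centre come from a stereospecific 1,2-allyl shift (vinylogous semipinacol) from the C1 carbinol to C10 of a 4-hydroxycyclohex-2-enone.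
4. The rearrangement substrate comes from α-alkylation of the γ-hydroxy enone, which comes from allylic oxidation of the product of a catalytic asymmetric allylation of 2-methylcyclohex-2-en-1-one.
5. Ring order: ring A is present from the starting enone; ring B is formed by metathesis.

## Assumptions

- Locants C1–C10 follow eudesmane numbering of the target: C10 carries the angular methyl, C1 the free OH, C4 the ester, C5 the ring-fusion H, C7 the OOH.
- (S)-BINOL is assumed to give the (S)-carbinol in step 1; if the sense of induction is opposite, (R)-BINOL is used.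
- 2-(Bromomethyl)-3-methylbut-1-ene is taken as a purchasable building block.

## Route

Step 1
Reactants: 1 2-methylcyclohex-2-en-1-one
Product: 2 (1S)-2-methyl-1-(prop-2-en-1-yl)cyclohex-2-en-1-ol
Conditions: tetraallylstannane (1.5 equiv), Ti(OiPr)4 (30 mol %), (S)-BINOL (30 mol %), iPrOH (20 equiv), CH2Cl2, rt
Reagents that add atoms: tetraallylstannane C=CC[Sn](CC=C)(CC=C)CC=C
Why: Titanium–BINOL-catalysed enantioselective 1,2-allylation of ketones with tetraallylstannane is established for 2-substituted cyclic enones, and the catalyst selects one carbonyl face to set the (S)-carbinol that later controls C10.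

Step 2
Reactants: 2 (1S)-2-methyl-1-(prop-2-en-1-yl)cyclohex-2-en-1-ol
Product: 3 (4S)-4-hydroxy-3-methyl-4-(prop-2-en-1-yl)cyclohex-2-en-1-one
Conditions: Rh2(cap)4 (dirhodium tetracaprolactamate, 1 mol %), t-BuOOH (70% aq., 5 equiv), K2CO3 (0.5 equiv), CH2Cl2, rt
Reagents that add atoms: tert-butyl hydroperoxide CC(C)(C)OO
Why: Radical-chain allylic C–H oxidation with tert-butylperoxyl radicals converts the ring CH2 next to the trisubstituted alkene (the site giving the most substituted allyl radical) into the enone carbonyl, while the tertiary carbinol cannot be oxidised and keeps its configuration.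

Step 3
Reactants: 3 (4S)-4-hydroxy-3-methyl-4-(prop-2-en-1-yl)cyclohex-2-en-1-one; 4 2-(bromomethyl)-3-methylbut-1-ene
Product: 6 (4S)-4-hydroxy-3-methyl-2-(3-methyl-2-methylidenebutyl)-4-(prop-2-en-1-yl)cyclohex-2-en-1-one, via methylidene ketone 5 (not isolated)
Conditions: KOtBu (2.2 equiv), t-BuOH/THF, 0 °C; 4 (1.05 equiv), 0 °C → rt; aq. NH4Cl
Reagents that add atoms: none
Why: Thermodynamic deprotonation of the β-methyl enone gives the extended dienolate, which is alkylated at the α-carbon by the allylic bromide (classical α-alkylation of 3-methylcyclohexenones), and the first-formed deconjugated ketone 5 re-conjugates under the base without touching the carbinol stereocentre.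

Step 4
Reactants: 6 (4S)-4-hydroxy-3-methyl-2-(3-methyl-2-methylidenebutyl)-4-(prop-2-en-1-yl)cyclohex-2-en-1-one
Product: 7 (2R)-2-methyl-3-(3-methyl-2-methylidenebutyl)-2-(prop-2-en-1-yl)-4-{[tri(propan-2-yl)silyl]oxy}cyclohex-3-en-1-one
Conditions: TIPSOTf (1.3 equiv), 2,6-di-tert-butyl-4-methylpyridine (1.5 equiv), CH2Cl2, −78 → −20 °C
Reagents that add atoms: tri(propan-2-yl)silyl trifluoromethanesulfonate CC(C)[Si](OS(=O)(=O)C(F)(F)F)(C(C)C)C(C)C
Why: Proposed new method: reversible O-silylation of the enone by the bulky silyl triflate (too hindered to silylate the tertiary alcohol quickly) gives a 1-silyloxyallyl cation whose tertiary terminus C10 lies next to the carbinol, the allyl group (held pseudoaxial by allylic strain with the vinylic methyl) shifts suprafacially from C1 to C10 with hydroxyl push, and the hindered pyridine removes the proton of the new ketone, so that the C1 configuration is transferred to the (R)-quaternary centre and the former enone is captured as a regiodefined silyl enol ether, the closest known chemistry being the semipinacol rearrangement in its vinylogous forms (amine-catalysed vinylogous α-ketol ring expansion of cyclobutanols and the acid-mediated quinol-to-enedione 1,2-shift), neither of which has been shown for an unstrained 4-hydroxycyclohex-2-enone with silyl triflate activation and enol silane capture.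

Step 5
Reactants: 7 (2R)-2-methyl-3-(3-methyl-2-methylidenebutyl)-2-(prop-2-en-1-yl)-4-{[tri(propan-2-yl)silyl]oxy}cyclohex-3-en-1-one
Product: 8 (8aR)-8a-methyl-6-(propan-2-yl)-4-{[tri(propan-2-yl)silyl]oxy}-2,3,8,8a-tetrahydronaphthalen-1(5H)-one
Conditions: second-generation Hoveyda–Grubbs catalyst (5 mol %), toluene, 60 °C, argon sparge
Reagents that add atoms: none
Why: Ring-closing metathesis of the allyl and 2-isopropylallyl groups closes ring B as a trisubstituted cyclohexene with loss of ethene, the tetrasubstituted silyl enol ether and the hindered ketone being inert to the ruthenium carbene and no stereocentre being touched.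

Step 6
Reactants: 8 (8aR)-8a-methyl-6-(propan-2-yl)-4-{[tri(propan-2-yl)silyl]oxy}-2,3,8,8a-tetrahydronaphthalen-1(5H)-one
Product: 10 (4R,4aR,8aR)-4-hydroxy-4a-methyl-7-(propan-2-yl)-3,4,4a,5,8,8a-hexahydronaphthalen-1(2H)-one, via hydroxy enol silane 9 (not isolated)
Conditions: NaBH4, MeOH/THF, −40 °C; then AcOH (excess), TBAF, THF, −40 → 0 °C
Reagents that add atoms: none
Why: Borohydride reduction attacks the C1 ketone from the α-face opposite the angular methyl (as in Wieland–Miescher-type ketones) to give the equatorial 1β-alcohol while C4 is still masked, and buffered fluoride desilylation then protonates the ring-fusion enolate at C5 kinetically from the same open α-face, giving the trans-fused ketone under non-equilibrating conditions.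

Step 7
Reactants: 10 (4R,4aR,8aR)-4-hydroxy-4a-methyl-7-(propan-2-yl)-3,4,4a,5,8,8a-hexahydronaphthalen-1(2H)-one; 11 prop-2-enoyl chloride (acryloyl chloride)
Product: 15 (1S,4R,4aR,8aR)-4-hydroxy-1,4a-dimethyl-7-(propan-2-yl)-1,2,3,4,4a,5,8,8a-octahydronaphthalen-1-yl prop-2-enoate, via trimethylsilyl ether 12 (not isolated), via lithium alkoxide 13 (not isolated), via silylated acrylate 14 (not isolated)
Conditions: HMDS, TMSCl (cat.), CH2Cl2, rt, then evaporate; MeLi (1.3 equiv), Et2O, −78 °C; 11 (2 equiv), −78 → 0 °C; aq. citric acid, THF, rt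
Reagents that add atoms: methyllithium [Li]C; hexamethyldisilazane C[Si](C)(C)N[Si](C)(C)C (silyl group present in 12 to 14 only)
Why: After transient silylation of the secondary alcohol, 1,2-addition of methyllithium to the C4 ketone follows the equatorial trajectory because the axial one is blocked by the syn-axial angular methyl (giving the axial 4β-alkoxide and equatorial 4α-methyl), the lithium alkoxide is acylated in situ, and the acidic work-up removes the trimethylsilyl group.

Step 8
Reactants: 15 (1S,4R,4aR,8aR)-4-hydroxy-1,4a-dimethyl-7-(propan-2-yl)-1,2,3,4,4a,5,8,8a-octahydronaphthalen-1-yl prop-2-enoate; 16 styrene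
Product: 17 (1S,4R,4aR,8aR)-4-hydroxy-1,4a-dimethyl-7-(propan-2-yl)-1,2,3,4,4a,5,8,8a-octahydronaphthalen-1-yl (2E)-3-phenylprop-2-enoate
Conditions: 16 (5 equiv), second-generation Hoveyda–Grubbs catalyst (5 mol %), CH2Cl2, 40 °C
Reagents that add atoms: none
Why: Olefin cross-metathesis of an acrylate with styrene gives the (E)-cinnamate selectively, the trisubstituted ring alkene being unreactive in cross-metathesis.

Step 9
Reactants: 17 (1S,4R,4aR,8aR)-4-hydroxy-1,4a-dimethyl-7-(propan-2-yl)-1,2,3,4,4a,5,8,8a-octahydronaphthalen-1-yl (2E)-3-phenylprop-2-enoate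
Product: 18 (1S,4R,4aR,7S,8aR)-7-hydroperoxy-4-hydroxy-1,4a-dimethyl-7-(propan-2-yl)-1,2,3,4,4a,7,8,8a-octahydronaphthalen-1-yl (2E)-3-phenylprop-2-enoate
Conditions: O2, tetraphenylporphyrin (1 mol %), CH2Cl2, −20 °C, white LED
Reagents that add atoms: dioxygen O=O
Why: Schenck ene reaction of singlet oxygen on the C7=C8 alkene from the α-face (the β-face is screened by the angular methyl and the axial ester), where only the pseudoaxial 9α-hydrogen is aligned for abstraction, delivers oxygen to C7 and shifts the double bond to C8=C9, and the sensitiser triplet is too low in energy to isomerise the cinnamate.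

## Compound list

1 | 2-methylcyclohex-2-en-1-one | CC1=CCCCC1=O | starting material
2 | (1S)-2-methyl-1-(prop-2-en-1-yl)cyclohex-2-en-1-ol | C=CC[C@@]1(O)CCCC=C1C | intermediate
3 | (4S)-4-hydroxy-3-methyl-4-(prop-2-en-1-yl)cyclohex-2-en-1-one | C=CC[C@@]1(O)CCC(=O)C=C1C | intermediate
4 | 2-(bromomethyl)-3-methylbut-1-ene | C=C(CBr)C(C)C | starting material
5 | (4S)-4-hydroxy-3-methylidene-2-(3-methyl-2-methylidenebutyl)-4-(prop-2-en-1-yl)cyclohexan-1-one, both C2 epimers, not isolated | C=CC[C@@]1(O)CCC(=O)C(CC(=C)C(C)C)C1=C | intermediate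
6 | (4S)-4-hydroxy-3-methyl-2-(3-methyl-2-methylidenebutyl)-4-(prop-2-en-1-yl)cyclohex-2-en-1-one | C=CC[C@@]1(O)CCC(=O)C(CC(=C)C(C)C)=C1C | intermediate
7 | (2R)-2-methyl-3-(3-methyl-2-methylidenebutyl)-2-(prop-2-en-1-yl)-4-{[tri(propan-2-yl)silyl]oxy}cyclohex-3-en-1-one | C=CC[C@@]1(C)C(=O)CCC(O[Si](C(C)C)(C(C)C)C(C)C)=C1CC(=C)C(C)C | intermediate
8 | (8aR)-8a-methyl-6-(propan-2-yl)-4-{[tri(propan-2-yl)silyl]oxy}-2,3,8,8a-tetrahydronaphthalen-1(5H)-one | CC(C)C1=CC[C@@]2(C)C(=O)CCC(O[Si](C(C)C)(C(C)C)C(C)C)=C2C1 | intermediate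
9 | (1R,8aR)-8a-methyl-6-(propan-2-yl)-4-{[tri(propan-2-yl)silyl]oxy}-1,2,3,5,8,8a-hexahydronaphthalen-1-ol, not isolated | CC(C)C1=CC[C@@]2(C)[C@H](O)CCC(O[Si](C(C)C)(C(C)C)C(C)C)=C2C1 | intermediate
10 | (4R,4aR,8aR)-4-hydroxy-4a-methyl-7-(propan-2-yl)-3,4,4a,5,8,8a-hexahydronaphthalen-1(2H)-one (1β-hydroxy-15-nor-eudesm-7-en-4-one, 5α-H) | CC(C)C1=CC[C@@]2(C)[C@H](O)CCC(=O)[C@@H]2C1 | intermediate
11 | prop-2-enoyl chloride (acryloyl chloride) | C=CC(=O)Cl | starting material
12 | (4R,4aR,8aR)-4a-methyl-7-(propan-2-yl)-4-[(trimethylsilyl)oxy]-3,4,4a,5,8,8a-hexahydronaphthalen-1(2H)-one, not isolated | CC(C)C1=CC[C@@]2(C)[C@H](O[Si](C)(C)C)CCC(=O)[C@@H]2C1 | intermediate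
13 | lithium (1S,4R,4aR,8aR)-1,4a-dimethyl-7-(propan-2-yl)-4-[(trimethylsilyl)oxy]-1,2,3,4,4a,5,8,8a-octahydronaphthalen-1-olate, not isolated | CC(C)C1=CC[C@@]2(C)[C@H](O[Si](C)(C)C)CC[C@](C)(O[Li])[C@@H]2C1 | intermediate
14 | (1S,4R,4aR,8aR)-1,4a-dimethyl-7-(propan-2-yl)-4-[(trimethylsilyl)oxy]-1,2,3,4,4a,5,8,8a-octahydronaphthalen-1-yl prop-2-enoate, not isolated | CC(C)C1=CC[C@@]2(C)[C@H](O[Si](C)(C)C)CC[C@](C)(OC(=O)C=C)[C@@H]2C1 | intermediate
15 | (1S,4R,4aR,8aR)-4-hydroxy-1,4a-dimethyl-7-(propan-2-yl)-1,2,3,4,4a,5,8,8a-octahydronaphthalen-1-yl prop-2-enoate (4β-acryloyloxy-eudesm-7-en-1β-ol) | CC(C)C1=CC[C@@]2(C)[C@H](O)CC[C@](C)(OC(=O)C=C)[C@@H]2C1 | intermediate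
16 | styrene | C=Cc1ccccc1 | starting material
17 | (1S,4R,4aR,8aR)-4-hydroxy-1,4a-dimethyl-7-(propan-2-yl)-1,2,3,4,4a,5,8,8a-octahydronaphthalen-1-yl (2E)-3-phenylprop-2-enoate (4β-cinnamoyloxy-eudesm-7-en-1β-ol) | CC(C)C1=CC[C@@]2(C)[C@H](O)CC[C@](C)(OC(=O)/C=C/c3ccccc3)[C@@H]2C1 | intermediate
18 | (1S,4R,4aR,7S,8aR)-7-hydroperoxy-4-hydroxy-1,4a-dimethyl-7-(propan-2-yl)-1,2,3,4,4a,7,8,8a-octahydronaphthalen-1-yl (2E)-3-phenylprop-2-enoate (4β-cinnamoyloxy-7α-hydroperoxy-eudesm-8-en-1β-ol) | CC(C)[C@]1(OO)C=C[C@@]2(C)[C@H](O)CC[C@](C)(OC(=O)/C=C/c3ccccc3)[C@@H]2C1 | target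

## Step count and risks

Total step count: 9. Longest linear sequence: 9 steps (1 → 18).

The three steps most likely to fail:

Risk 1, step 4 (the proposed new 1,2-allyl shift). It may lose to silylation of the tertiary alcohol or to γ-deprotonation giving a silyl dienol ether. The fallback uses known chemistry, sets out from 6 and comes back at 7. Weitz–Scheffer epoxidation of 6 (H2O2, NaOH, MeOH, 0 °C; hydroperoxide adds to C10 anti to the allyl group) gives (5S)-5-hydroxy-6-methyl-1-(3-methyl-2-methylidenebutyl)-5-(prop-2-en-1-yl)-7-oxabicyclo[4.1.0]heptan-2-one F1, with the oxirane oxygen cis to the hydroxyl. BF3·OEt2 in CH2Cl2 at −78 °C opens the oxirane at the tertiary carbon next to the carbinol, and the allyl group shifts anti to the leaving oxygen (the established semipinacol rearrangement of 2,3-epoxy alcohols). This gives (2R,3R)-3-hydroxy-2-methyl-3-(3-methyl-2-methylidenebutyl)-2-(prop-2-en-1-yl)cyclohexane-1,4-dione F2. SmI2 in THF/HMPA at −78 °C then cleaves the C–O bond alpha to the C4 ketone, and the trivalent samarium enolate is trapped with TIPSOTf to give 7.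

Risk 2, step 2 (allylic oxidation). The allyl side chain and the vinylic methyl offer competing allylic C–H bonds. The fallback sets out from 2 and comes back at 3. Silylation (TESOTf, 2,6-lutidine, CH2Cl2, −78 °C) gives triethyl{[(1S)-2-methyl-1-(prop-2-en-1-yl)cyclohex-2-en-1-yl]oxy}silane F3. Stoichiometric hexavalent chromium oxidation (CrO3, 3,5-dimethylpyrazole, CH2Cl2, −20 °C) now has no free tertiary allylic alcohol to transpose and gives (4S)-3-methyl-4-(prop-2-en-1-yl)-4-[(triethylsilyl)oxy]cyclohex-2-en-1-one F4. TBAF in THF removes the silyl group to give 3.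

Risk 3, step 3 (dienolate α-alkylation). Possible side reactions are α′-alkylation, double alkylation and O-alkylation of the tertiary alkoxide. The fallback sets out from 3 (with the stannane made from 4) and comes back at 6. α-Iodination (I2, pyridine, CH2Cl2, rt) gives (4S)-4-hydroxy-2-iodo-3-methyl-4-(prop-2-en-1-yl)cyclohex-2-en-1-one F5. Bromide 4 with Bu3SnLi (THF, −78 °C) gives tributyl(3-methyl-2-methylidenebutyl)stannane F6, whose allyl termini are equivalent. Stille coupling of F5 with F6 (Pd2(dba)3, AsPh3, CuI, DMF, 50 °C) gives 6.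

Further compounds

F1 | step 4 | (5S)-5-hydroxy-6-methyl-1-(3-methyl-2-methylidenebutyl)-5-(prop-2-en-1-yl)-7-oxabicyclo[4.1.0]heptan-2-one, oxirane oxygen cis to the hydroxyl | C=CC[C@@]1(O)CCC(=O)[C@]2(CC(=C)C(C)C)O[C@]12C
F2 | step 4 | (2R,3R)-3-hydroxy-2-methyl-3-(3-methyl-2-methylidenebutyl)-2-(prop-2-en-1-yl)cyclohexane-1,4-dione | C=CC[C@@]1(C)C(=O)CCC(=O)[C@@]1(O)CC(=C)C(C)C
F3 | step 2 | triethyl{[(1S)-2-methyl-1-(prop-2-en-1-yl)cyclohex-2-en-1-yl]oxy}silane | C=CC[C@@]1(O[Si](CC)(CC)CC)CCCC=C1C
F4 | step 2 | (4S)-3-methyl-4-(prop-2-en-1-yl)-4-[(triethylsilyl)oxy]cyclohex-2-en-1-one | C=CC[C@@]1(O[Si](CC)(CC)CC)CCC(=O)C=C1C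
F5 | step 3 | (4S)-4-hydroxy-2-iodo-3-methyl-4-(prop-2-en-1-yl)cyclohex-2-en-1-one | C=CC[C@@]1(O)CCC(=O)C(I)=C1C
F6 | step 3 | tributyl(3-methyl-2-methylidenebutyl)stannane | CCCC[Sn](CCCC)(CCCC)CC(=C)C(C)C
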